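**Retrosynthetic overview**
1. Target 19 ⇒ hydroxy enol 18: the dihydrofuran ring (O1–C7a) closes last, by cyclodehydration of the benzylic alcohol onto the vinylogous acid.
2. 18 ⇒ acyclic 3,5-dioxo aldehyde 16: the six-membered carbocycle closes first, by an intramolecular aldol condensation (C3a–C4).
3. 16 ⇒ aldol union (C7–C7a) of aldehyde 7 (aryl, C2, C3, C3a, C7a) with methyl ketone 13 (C4–C7, carrying the C5 stereocentre).
4. 7 ⇒ anti-crotylation of 3,4,5-trimethoxybenzaldehyde (sets C2, C3); 13 ⇒ Sharpless epoxidation and invertive methanolysis of the allyl-Grignard adduct of but-2-yn-1-ol (sets C5).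

Assumption: an operation run in one flask with a non-isolated intermediate counts as one step; atom labels C2–C7a follow the benzofuranone numbering of the target.

**Fragment A (aldehyde 7)**

Step 1
Reactants: 1 3,4,5-trimethoxybenzaldehyde
Product: 3 (1S,2S)-2-methyl-1-(3,4,5-trimethoxyphenyl)but-3-en-1-ol, via diisopinocampheylborinate ester 2 (not isolated)
Conditions: trans-2-butene, KOt-Bu, n-BuLi, THF, −78 → −45 °C; (−)-Ipc2BOMe, −78 °C; BF3·OEt2; 1, −78 °C; then NaOH, H2O2, rt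
Reagents that add atoms: (E)-crotyldiisopinocampheylborane, C/C=C/CB([C@@H]1C[C@@H]2C[C@H]([C@H]1C)C2(C)C)[C@@H]1C[C@@H]2C[C@H]([C@H]1C)C2(C)C, made in the flask from trans-2-butene, C/C=C/C (the crotyl group stays in 3, the Ipc2B unit only in 2)
Why: Brown crotylboration through a chair Zimmerman–Traxler transition state; the E-crotyl geometry gives the anti relationship and the (−)-Ipc2B reagent [(+)-α-pinene series] adds to the Si face of the aldehyde, setting C2 and C3 as (1S,2S).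

Step 2
Reactants: 3 (1S,2S)-2-methyl-1-(3,4,5-trimethoxyphenyl)but-3-en-1-ol
Product: 4 tert-butyl(dimethyl){[(1S,2S)-2-methyl-1-(3,4,5-trimethoxyphenyl)but-3-en-1-yl]oxy}silane
Conditions: TBSOTf, 2,6-lutidine, CH2Cl2, 0 °C
Reagents that add atoms: tert-butyldimethylsilyl triflate, CC(C)(C)[Si](C)(C)OS(=O)(=O)C(F)(F)F
Why: Silyl ether protection of the hindered benzylic alcohol with the reactive triflate; no stereocentre is touched.

Step 3
Reactants: 4 tert-butyl(dimethyl){[(1S,2S)-2-methyl-1-(3,4,5-trimethoxyphenyl)but-3-en-1-yl]oxy}silane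
Product: 6 (3S,4S)-4-{[tert-butyl(dimethyl)silyl]oxy}-3-methyl-4-(3,4,5-trimethoxyphenyl)butan-1-ol, via alkyl-9-BBN adduct 5 (not isolated)
Conditions: 9-BBN, THF, 0 °C → rt; then NaOH, H2O2, 0 °C → rt
Reagents that add atoms: 9-BBN, [H]B1C2CCCC1CCC2 (boron of 5 only); hydrogen peroxide, OO (hydroxyl oxygen of 6)
Why: Anti-Markovnikov hydroboration–oxidation of the only alkene in this fragment gives the primary alcohol (C7a) without touching C2 or C3.

Step 4
Reactants: 6 (3S,4S)-4-{[tert-butyl(dimethyl)silyl]oxy}-3-methyl-4-(3,4,5-trimethoxyphenyl)butan-1-ol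
Product: 7 (3S,4S)-4-{[tert-butyl(dimethyl)silyl]oxy}-3-methyl-4-(3,4,5-trimethoxyphenyl)butanal
Conditions: Dess–Martin periodinane, NaHCO3, CH2Cl2, 0 °C → rt
Reagents that add atoms: none
Why: Dess–Martin oxidation stops at the aldehyde; the stereocentres are β and γ to the carbonyl and cannot epimerise.

**Fragment B (ketone 13)**

Step 5
Reactants: 8 but-2-yn-1-ol
Product: 9 (2E)-2-ethylidenepent-4-en-1-ol
Conditions: allylMgBr (3 equiv), CuI (10 mol %), Et2O, 0 °C → reflux; aq. NH4Cl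
Reagents that add atoms: allylmagnesium bromide, C=CC[Mg]Br
Why: Hydroxyl-directed anti-carbomagnesiation of a propargylic alcohol puts allyl on C2 and magnesium on C3 in a chelate, so protonation gives the E-alkene.

Step 6
Reactants: 9 (2E)-2-ethylidenepent-4-en-1-ol
Product: 10 [(2S,3S)-3-methyl-2-(prop-2-en-1-yl)oxiran-2-yl]methanol
Conditions: Ti(OiPr)4 (10 mol %), L-(+)-DET (12 mol %), t-BuOOH, 4 Å MS, CH2Cl2, −20 °C
Reagents that add atoms: tert-butyl hydroperoxide, CC(C)(C)OO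
Why: Katsuki–Sharpless asymmetric epoxidation acts only on the allylic alkene; L-(+)-tartrate gives the (2S,3S) epoxide, the same facial sense as for tiglyl alcohol.

Step 7
Reactants: 10 [(2S,3S)-3-methyl-2-(prop-2-en-1-yl)oxiran-2-yl]methanol
Product: 11 (2R,3S)-2-methoxy-2-(prop-2-en-1-yl)butane-1,3-diol
Conditions: CSA (5 mol %), MeOH, 0 °C → rt
Reagents that add atoms: methanol, CO
Why: Acid-catalysed (borderline SN2) epoxide methanolysis at the tertiary carbon with backside attack inverts C2 and so sets the C5 methyl ether configuration, while C3 keeps its oxygen; regio- and stereo-isomers are diastereomers and are removed by chromatography.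

Step 8
Reactants: 11 (2R,3S)-2-methoxy-2-(prop-2-en-1-yl)butane-1,3-diol
Product: 12 (2S,3R)-3-methoxy-3-{[(triethylsilyl)oxy]methyl}hex-5-en-2-ol
Conditions: TESCl, imidazole, CH2Cl2, −20 → 0 °C
Reagents that add atoms: chlorotriethylsilane, CC[Si](CC)(CC)Cl
Why: Selective silylation of the primary over the more hindered secondary hydroxyl.

Step 9
Reactants: 12 (2S,3R)-3-methoxy-3-{[(triethylsilyl)oxy]methyl}hex-5-en-2-ol
Product: 13 (3R)-3-methoxy-3-{[(triethylsilyl)oxy]methyl}hex-5-en-2-one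
Conditions: Dess–Martin periodinane, NaHCO3, CH2Cl2, 0 °C → rt
Reagents that add atoms: none
Why: Dess–Martin oxidation of the secondary alcohol; the adjacent stereocentre is quaternary and cannot epimerise.

**Union and ring closures**

Step 10
Reactants: 13 (3R)-3-methoxy-3-{[(triethylsilyl)oxy]methyl}hex-5-en-2-one; 7 (3S,4S)-4-{[tert-butyl(dimethyl)silyl]oxy}-3-methyl-4-(3,4,5-trimethoxyphenyl)butanal
Product: 15 (4R,9S,10S)-10-{[tert-butyl(dimethyl)silyl]oxy}-7-hydroxy-4-methoxy-9-methyl-4-{[(triethylsilyl)oxy]methyl}-10-(3,4,5-trimethoxyphenyl)dec-1-en-5-one (both C7 epimers), via lithium enolate 14 (not isolated)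
Conditions: LDA, THF, −78 °C; then 7, −78 °C; aq. NH4Cl
Reagents that add atoms: lithium diisopropylamide, [Li]N(C(C)C)C(C)C (lithium of 14 only; nothing stays in 15)
Why: Directed lithium aldol addition; ketone 13 can enolise only at its methyl group (C7) and adds to the aldehyde faster than proton transfer, and the new carbinol centre is removed in the next step.

Step 11
Reactants: 15 (4R,9S,10S)-10-{[tert-butyl(dimethyl)silyl]oxy}-7-hydroxy-4-methoxy-9-methyl-4-{[(triethylsilyl)oxy]methyl}-10-(3,4,5-trimethoxyphenyl)dec-1-en-5-one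
Product: 16 (2R,7S,8S)-8-{[tert-butyl(dimethyl)silyl]oxy}-2-methoxy-7-methyl-3,5-dioxo-2-(prop-2-en-1-yl)-8-(3,4,5-trimethoxyphenyl)octanal
Conditions: (COCl)2, DMSO, CH2Cl2, −78 °C; 15, −78 → −40 °C; Et3N, −78 → 0 °C; used crude
Reagents that add atoms: none
Why: Swern oxidation converts the secondary alcohol to the ketone and, on warming, oxidises the primary TES ether directly to the aldehyde while the secondary TBS ether survives; both oxygens are activated before base is added, so no lactol or lactone can form.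

Step 12
Reactants: 16 (2R,7S,8S)-8-{[tert-butyl(dimethyl)silyl]oxy}-2-methoxy-7-methyl-3,5-dioxo-2-(prop-2-en-1-yl)-8-(3,4,5-trimethoxyphenyl)octanal
Product: 19 (2S,3S,5R)-5-methoxy-3-methyl-5-(prop-2-en-1-yl)-2-(3,4,5-trimethoxyphenyl)-2,3-dihydro-1-benzofuran-6(5H)-one, via silyl-protected cyclohexadienone enol 17 (not isolated), via desilylated cyclohexadienone enol 18 (not isolated)
Conditions: DBU (1.2 equiv), 4 Å MS, MeCN, 0 °C → rt; then 48 % aq. HF, 0 °C → rt
Reagents that add atoms: none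
Why: Intramolecular aldol condensation of the polyketide type: only the C3a enolate can reach the non-enolisable aldehyde (six-membered ring) and dehydration gives the vinylogous acid; HF then removes the TBS group and the benzylic hydroxyl condenses at C7a to form the cyclic enol ether, with the C2–O bond and all three stereocentres untouched.

**Compound list**
1 | 3,4,5-trimethoxybenzaldehyde | COc1cc(C=O)cc(OC)c1OC | starting material
2 | (1S,2S)-2-methyl-1-(3,4,5-trimethoxyphenyl)but-3-en-1-yl diisopinocampheylborinate (not isolated) | B(O[C@H](c1cc(OC)c(OC)c(OC)c1)[C@H](C=C)C)([C@@H]1C[C@@H]2C[C@H]([C@H]1C)C2(C)C)[C@@H]1C[C@@H]2C[C@H]([C@H]1C)C2(C)C | intermediate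
3 | (1S,2S)-2-methyl-1-(3,4,5-trimethoxyphenyl)but-3-en-1-ol | O[C@H](c1cc(OC)c(OC)c(OC)c1)[C@H](C=C)C | intermediate
4 | tert-butyl(dimethyl){[(1S,2S)-2-methyl-1-(3,4,5-trimethoxyphenyl)but-3-en-1-yl]oxy}silane | CC(C)(C)[Si](C)(C)O[C@H](c1cc(OC)c(OC)c(OC)c1)[C@H](C=C)C | intermediate
5 | 9-[(3S,4S)-4-{[tert-butyl(dimethyl)silyl]oxy}-3-methyl-4-(3,4,5-trimethoxyphenyl)butyl]-9-borabicyclo[3.3.1]nonane (not isolated) | CC(C)(C)[Si](C)(C)O[C@H](c1cc(OC)c(OC)c(OC)c1)[C@H](CCB1C2CCCC1CCC2)C | intermediate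
6 | (3S,4S)-4-{[tert-butyl(dimethyl)silyl]oxy}-3-methyl-4-(3,4,5-trimethoxyphenyl)butan-1-ol | CC(C)(C)[Si](C)(C)O[C@H](c1cc(OC)c(OC)c(OC)c1)[C@H](CCO)C | intermediate
7 | (3S,4S)-4-{[tert-butyl(dimethyl)silyl]oxy}-3-methyl-4-(3,4,5-trimethoxyphenyl)butanal | CC(C)(C)[Si](C)(C)O[C@H](c1cc(OC)c(OC)c(OC)c1)[C@H](CC=O)C | intermediate
8 | but-2-yn-1-ol | CC#CCO | starting material
9 | (2E)-2-ethylidenepent-4-en-1-ol | C/C=C(/CO)CC=C | intermediate
10 | [(2S,3S)-3-methyl-2-(prop-2-en-1-yl)oxiran-2-yl]methanol | OC[C@]1(CC=C)O[C@H]1C | intermediate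
11 | (2R,3S)-2-methoxy-2-(prop-2-en-1-yl)butane-1,3-diol | OC[C@](OC)(CC=C)[C@H](C)O | intermediate
12 | (2S,3R)-3-methoxy-3-{[(triethylsilyl)oxy]methyl}hex-5-en-2-ol | CC[Si](CC)(CC)OC[C@](OC)(CC=C)[C@H](C)O | intermediate
13 | (3R)-3-methoxy-3-{[(triethylsilyl)oxy]methyl}hex-5-en-2-one | CC(=O)[C@@](OC)(CC=C)CO[Si](CC)(CC)CC | intermediate
14 | lithium (3R)-3-methoxy-3-{[(triethylsilyl)oxy]methyl}hexa-1,5-dien-2-olate (not isolated) | [Li]OC(=C)[C@@](OC)(CC=C)CO[Si](CC)(CC)CC | intermediate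
15 | (4R,9S,10S)-10-{[tert-butyl(dimethyl)silyl]oxy}-7-hydroxy-4-methoxy-9-methyl-4-{[(triethylsilyl)oxy]methyl}-10-(3,4,5-trimethoxyphenyl)dec-1-en-5-one (C7 epimers) | C=CC[C@@](OC)(CO[Si](CC)(CC)CC)C(=O)CC(O)C[C@H](C)[C@H](O[Si](C)(C)C(C)(C)C)c1cc(OC)c(OC)c(OC)c1 | intermediate
16 | (2R,7S,8S)-8-{[tert-butyl(dimethyl)silyl]oxy}-2-methoxy-7-methyl-3,5-dioxo-2-(prop-2-en-1-yl)-8-(3,4,5-trimethoxyphenyl)octanal | C=CC[C@@](OC)(C=O)C(=O)CC(=O)C[C@H](C)[C@H](O[Si](C)(C)C(C)(C)C)c1cc(OC)c(OC)c(OC)c1 | intermediate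
17 | (6R)-4-[(1S,2S)-1-{[tert-butyl(dimethyl)silyl]oxy}-1-(3,4,5-trimethoxyphenyl)propan-2-yl]-3-hydroxy-6-methoxy-6-(prop-2-en-1-yl)cyclohexa-2,4-dien-1-one (not isolated) | C=CC[C@@]1(OC)C=C(C(O)=CC1=O)[C@H](C)[C@H](O[Si](C)(C)C(C)(C)C)c1cc(OC)c(OC)c(OC)c1 | intermediate
18 | (6R)-3-hydroxy-4-[(1S,2S)-1-hydroxy-1-(3,4,5-trimethoxyphenyl)propan-2-yl]-6-methoxy-6-(prop-2-en-1-yl)cyclohexa-2,4-dien-1-one (not isolated) | C=CC[C@@]1(OC)C=C(C(O)=CC1=O)[C@H](C)[C@H](O)c1cc(OC)c(OC)c(OC)c1 | intermediate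
19 | (2S,3S,5R)-5-methoxy-3-methyl-5-(prop-2-en-1-yl)-2-(3,4,5-trimethoxyphenyl)-2,3-dihydro-1-benzofuran-6(5H)-one | C=CC[C@@]1(OC)C=C2C(=CC1=O)O[C@H](c1cc(OC)c(OC)c(OC)c1)[C@H]2C | target

**Totals**
Total step count: 12 (steps 1–4 to aldehyde 7, steps 5–9 to ketone 13, steps 10–12 union and ring closures).
Longest linear sequence: 8 steps (8 → 13 → 19, steps 5–12).

**Three steps most likely to fail**

Step 7 (regiochemistry and degree of inversion in the methanolysis). Fallback: set out from allylic alcohol 9 and keep the epoxide oxygen on the quaternary carbon instead of displacing it. Sharpless epoxidation with D-(−)-DET gives the enantiomeric epoxy alcohol [(2R,3R)-3-methyl-2-(prop-2-en-1-yl)oxiran-2-yl]methanol F1. Ti(OiPr)4-mediated opening with benzoic acid at the secondary carbon (inversion at C3, tertiary C–O bond untouched) gives (2S,3R)-3-hydroxy-3-(hydroxymethyl)hex-5-en-2-yl benzoate F2. TESCl and imidazole silylate the primary hydroxyl to give (2S,3R)-3-hydroxy-3-{[(triethylsilyl)oxy]methyl}hex-5-en-2-yl benzoate F3. MeOTf with 2,6-di-tert-butyl-4-methylpyridine methylates the tertiary hydroxyl to give (2S,3R)-3-methoxy-3-{[(triethylsilyl)oxy]methyl}hex-5-en-2-yl benzoate F4. K2CO3 in MeOH removes the benzoate and the route is rejoined at 12.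

Step 11 (one-flask oxidation of a hindered primary TES ether next to a forming 1,3-diketone). Fallback: set out from diol 11 and carry C4 through the coupling as an acetal, so that the aldehyde is released by hydrolysis and not by oxidation. Swern oxidation of 11 gives (2R)-2-methoxy-3-oxo-2-(prop-2-en-1-yl)butanal F5. HC(OMe)3, PPTS and MeOH acetalise only the aldehyde to give (3R)-3-(dimethoxymethyl)-3-methoxyhex-5-en-2-one F6. LDA and then aldehyde 7 give (4R,9S,10S)-10-{[tert-butyl(dimethyl)silyl]oxy}-4-(dimethoxymethyl)-7-hydroxy-4-methoxy-9-methyl-10-(3,4,5-trimethoxyphenyl)dec-1-en-5-one F7. Dess–Martin oxidation of the single hydroxyl gives (4R,9S,10S)-10-{[tert-butyl(dimethyl)silyl]oxy}-4-(dimethoxymethyl)-4-methoxy-9-methyl-10-(3,4,5-trimethoxyphenyl)dec-1-ene-5,7-dione F8. Mild aqueous acid (LiBF4 in wet MeCN) hydrolyses the acetal and the route is rejoined at 16.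

Step 12 (the base-mediated aldol condensation may be slow or lose the formyl group by retro-Claisen cleavage). Fallback: set out from 16 and reverse the order of the two ring closures. HF·pyridine in THF removes the TBS group and the freed alcohol cyclodehydrates onto C7a to give (2R)-2-methoxy-3-oxo-4-[(2E,4S,5S)-4-methyl-5-(3,4,5-trimethoxyphenyl)oxolan-2-ylidene]-2-(prop-2-en-1-yl)butanal F9. TMSOTf and Et3N in CH2Cl2 (−78 °C → rt) then close the carbocycle by an intramolecular vinylogous Mukaiyama aldol at the oxolane CH2, and acidic work-up eliminates silanol to give 19.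

**Further compounds**
F1 | step 7 | [(2R,3R)-3-methyl-2-(prop-2-en-1-yl)oxiran-2-yl]methanol | OC[C@@]1(CC=C)O[C@@H]1C
F2 | step 7 | (2S,3R)-3-hydroxy-3-(hydroxymethyl)hex-5-en-2-yl benzoate | OC[C@](O)(CC=C)[C@H](C)OC(=O)c1ccccc1
F3 | step 7 | (2S,3R)-3-hydroxy-3-{[(triethylsilyl)oxy]methyl}hex-5-en-2-yl benzoate | CC[Si](CC)(CC)OC[C@](O)(CC=C)[C@H](C)OC(=O)c1ccccc1
F4 | step 7 | (2S,3R)-3-methoxy-3-{[(triethylsilyl)oxy]methyl}hex-5-en-2-yl benzoate | CC[Si](CC)(CC)OC[C@](OC)(CC=C)[C@H](C)OC(=O)c1ccccc1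
F5 | step 11 | (2R)-2-methoxy-3-oxo-2-(prop-2-en-1-yl)butanal | CC(=O)[C@@](OC)(CC=C)C=O
F6 | step 11 | (3R)-3-(dimethoxymethyl)-3-methoxyhex-5-en-2-one | CC(=O)[C@@](OC)(CC=C)C(OC)OC
F7 | step 11 | (4R,9S,10S)-10-{[tert-butyl(dimethyl)silyl]oxy}-4-(dimethoxymethyl)-7-hydroxy-4-methoxy-9-methyl-10-(3,4,5-trimethoxyphenyl)dec-1-en-5-one | C=CC[C@@](OC)(C(OC)OC)C(=O)CC(O)C[C@H](C)[C@H](O[Si](C)(C)C(C)(C)C)c1cc(OC)c(OC)c(OC)c1
F8 | step 11 | (4R,9S,10S)-10-{[tert-butyl(dimethyl)silyl]oxy}-4-(dimethoxymethyl)-4-methoxy-9-methyl-10-(3,4,5-trimethoxyphenyl)dec-1-ene-5,7-dione | C=CC[C@@](OC)(C(OC)OC)C(=O)CC(=O)C[C@H](C)[C@H](O[Si](C)(C)C(C)(C)C)c1cc(OC)c(OC)c(OC)c1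
F9 | step 12 | (2R)-2-methoxy-3-oxo-4-[(2E,4S,5S)-4-methyl-5-(3,4,5-trimethoxyphenyl)oxolan-2-ylidene]-2-(prop-2-en-1-yl)butanal | C=CC[C@@](OC)(C=O)C(=O)/C=C1\C[C@H](C)[C@H](O1)c1cc(OC)c(OC)c(OC)c1
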